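The closed vessel was stirred at constant temperature, and solid D fed E, which could go on to J, G, Q or, with X, to L.

- elm: D 3 M; X 1.8 M; run made earlier
- flask: D 3.0 M; X 0.900 M; time 3.0 d
elm run (percent of the D charged)

| time / h | J / % | D / % |
|---|---|---|
| 1.50 | 12.3 | 0 |
| 4.00 | 21.4 | 0.4 |
| 10.0 | 18.9 | 0.2 |
| 20.0 | 15.4 | 0.6 |

(readings scatter by 0.5 percentage points)
- percentages count the D that a species holds: one Q counts as two
- solid, in amounts per volume of the solution: D
- steps thought possible: G <-> E; E + X -> L; J <-> G; 2 E -> Q; D <-> E; E <-> J
- at the start none of D is in solution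
- no earlier run changes the charge of X; that part of a forecast is a guess
* when, up to 3.0 d, the flask holds most J
* the amount of J, in percent of the D charged, at that time

From 4.00 h to 20.0 h, the elm J readings fell at a pseudo-first-order 0.0206 /h. Carried back to zero time, they gave 23.2%, which I took as J's share of the charge not turned into L. I scaled that fall to the flask's [X] and kept the elm's best reading time, 0.17 d, which gave me 22.3% of J. With X as limiting reagent, one X per E, L in the flask could reach 30.0%. With L at that bound, my share gave 16.3% of J, less than my peak, so I expected an early maximum.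

The forecast gave 32% at 0.4 d, arguing that “Halving X should roughly halve the L route”. The flask gave 24.1% at 0.233 d.

    G ⇌ E (k = 0.543 /h)
    E + X → L (k = 1.47 /M/h)
    J ⇌ G (K = 2.50, k = 0.555 /h)
    2 E → Q (k = 0.0979 /M/h)
    D ⇌ E, rate k5*(cs5 - [E]) while solid is left; crystals form when [E] > cs5 (solubility = 2.40 M, k = 1.02 /h)
    E ⇌ J (K = 14.1, k = 0.474 /h)

At its best time the flask held 24.1% of J and 13.6% of L, so J's share of the charge not in L was then 27.9%. At 3.00 d, with 29.8% of L, that share gave 19.6%, and the flask held 19.4%. The neighbouring flask with 1.5 M of X reached 48.9% of L by 3.00 d. There my 23.2% gave 11.9% of J and the flask's share gave 14.3%. That neighbour ended with 14.1%.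

(The data are calculated from invented constants; the scatter is artificial.)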